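**Strategy.** Ring A is not attached as a finished arene; it is grown on the ketone carbon. The disconnection opens the A-C3–A-C4 bond (equivalent to A-C2–A-C3 before desymmetrisation) and unfolds ring A into a 3-aroylheptane-2,4,6-trione, stored as the 3-aroyl-2,6-dimethyl-4-pyranone 15 whose aroyl group is the complete, protected ring B. Mg(OMe)2 opens the pyranone and one aldol aromatisation delivers the hindered benzophenone 17. The step exploits the orcinol pattern of ring A: oxygens on A-C1 and A-C5 flanking the ketone-bearing A-C6, methyl on A-C3. Ring B comes from 3,5-dihydroxybenzoic acid by two amide-directed metalations; methylation, bromination and unmasking of the aldehyde finish the route.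

Key step: step 10

Remark on numbering: ring A is A-C1 (OMe), A-C2 (H), A-C3 (Me), A-C4 (Br), A-C5 (OH), A-C6 (ketone); ring B is B-C1 (ketone), B-C2 (CHO), B-C3 (OH), B-C4 (H), B-C5 (OH), B-C6 (prenyl). Ar stands for the protected ring B, 3,5-bis(methoxymethoxy)-2-(3-methylbut-2-en-1-yl)-6-[(triisopropylsilyloxy)methyl]phenyl.

Assumption: hydroxy ketones 10 and 20 are drawn open, although each can rest partly as its five-membered cyclic hemiketal; the following step draws on the open form in both cases. Hemiketal 14 is a transient mixture of racemic diastereomers whose two stereocentres vanish on dehydration, and trione 16 is drawn in its keto form although it exists as the magnesium enolate.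

**Step 1**
Reactants: 1 3,5-dihydroxybenzoic acid
Product: 3 3,5-bis(methoxymethoxy)benzoic acid, via methoxymethyl ester 2 (not isolated)
Conditions: MOMCl, i-Pr2NEt, CH2Cl2, 0 °C to rt; then LiOH, THF/MeOH/H2O, rt; dilute HCl to pH 4 at 0 °C
Reagents that add atoms: chloromethyl methyl ether, COCCl; lithium hydroxide, [Li+].[OH-]
Why: Williamson-type alkylation with the chloromethyl ether caps both phenols and the carboxylate, and hydroxide then cleaves only the acyl acetal (ester hydrolysis), since aryl methoxymethyl ethers are inert to base.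

**Step 2**
Reactants: 3 3,5-bis(methoxymethoxy)benzoic acid
Product: 4 N,N-diethyl-3,5-bis(methoxymethoxy)benzamide
Conditions: CDI, THF, rt; then Et2NH, 50 °C
Reagents that add atoms: diethylamine, CCNCC
Why: Amide coupling through the acyl imidazolide (CDI activation) runs under neutral conditions that leave the acetal ethers untouched.

**Step 3**
Reactants: 4 N,N-diethyl-3,5-bis(methoxymethoxy)benzamide; 5 1-bromo-3-methylbut-2-ene (prenyl bromide)
Product: 6 N,N-diethyl-3,5-bis(methoxymethoxy)-2-(3-methylbut-2-en-1-yl)benzamide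
Conditions: s-BuLi, TMEDA, THF, −78 °C; CuBr·SMe2, −78 to −40 °C; 5, −78 °C to rt
Reagents that add atoms: 1-bromo-3-methylbut-2-ene (5), CC(C)=CCBr
Why: Directed ortho-metalation: the diethylamide, the stronger director, cooperates with the neighbouring OMOM group so that s-BuLi/TMEDA removes the hydrogen between them under kinetic control, and the arylcopper formed by transmetalation substitutes prenyl bromide at its primary carbon (SN2 allylation), giving the linear prenyl group.

**Step 4**
Reactants: 6 N,N-diethyl-3,5-bis(methoxymethoxy)-2-(3-methylbut-2-en-1-yl)benzamide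
Product: 7 N,N-diethyl-2-formyl-3,5-bis(methoxymethoxy)-6-(3-methylbut-2-en-1-yl)benzamide
Conditions: s-BuLi, TMEDA, THF, −78 °C, short metalation time; DMF, −78 to 0 °C; aq NH4Cl
Reagents that add atoms: N,N-dimethylformamide, CN(C)C=O
Why: A second directed ortho-metalation takes the only remaining hydrogen flanked by the amide and an OMOM group, where complex-induced ring deprotonation by s-BuLi/TMEDA at −78 °C should be faster than lateral deprotonation of the prenyl CH2, and the aryllithium is formylated by DMF.

**Step 5**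
Reactants: 7 N,N-diethyl-2-formyl-3,5-bis(methoxymethoxy)-6-(3-methylbut-2-en-1-yl)benzamide
Product: 9 4,6-bis(methoxymethoxy)-7-(3-methylbut-2-en-1-yl)-2-benzofuran-1(3H)-one (phthalide), via hydroxymethyl amide 8 (not isolated)
Conditions: NaBH4, MeOH, 0 °C; then AcOH, 40 °C
Reagents that add atoms: none
Why: Hydride reduction of the aldehyde places a benzylic hydroxyl against the twisted amide carbonyl, and weak acid triggers intramolecular N-to-O acyl transfer (lactonisation to the phthalide), which turns the inert diethylamide into an acyl donor while the acetal ethers tolerate acetic acid.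

**Step 6**
Reactants: 9 4,6-bis(methoxymethoxy)-7-(3-methylbut-2-en-1-yl)-2-benzofuran-1(3H)-one
Product: 10 1-[2-(hydroxymethyl)-3,5-bis(methoxymethoxy)-6-(3-methylbut-2-en-1-yl)phenyl]ethan-1-one
Conditions: MeLi (1.05 equiv), THF, −78 °C; aq NH4Cl at −78 °C
Reagents that add atoms: methyllithium, [Li]C
Why: Addition of MeLi to the lactone stops after one equivalent because the tetrahedral lithium hemiketal alkoxide persists at −78 °C until the cold quench (organolithium mono-addition to a lactone).

**Step 7**
Reactants: 10 1-[2-(hydroxymethyl)-3,5-bis(methoxymethoxy)-6-(3-methylbut-2-en-1-yl)phenyl]ethan-1-one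
Product: 11 1-[3,5-bis(methoxymethoxy)-2-(3-methylbut-2-en-1-yl)-6-[(triisopropylsilyloxy)methyl]phenyl]ethan-1-one (ArCOCH3)
Conditions: TIPSCl, imidazole, DMF, rt
Reagents that add atoms: chlorotriisopropylsilane, CC(C)[Si](Cl)(C(C)C)C(C)C
Why: Silylation of the primary hydroxyl of the open-chain tautomer; the tertiary hemiketal hydroxyl is too hindered for TIPSCl, so ring–chain equilibration funnels all material to the silyl ether.

**Step 8**
Reactants: 11 ArCOCH3
Product: 12 1-Ar-butane-1,3-dione
Conditions: NaH, EtOAc, THF, 0 to 50 °C; aq NH4Cl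
Reagents that add atoms: ethyl acetate, CCOC(C)=O
Why: Crossed Claisen condensation: the enolate of the methyl ketone, its only enolisable site, attacks ethyl acetate and deprotonation of the resulting 1,3-diketone drives the reaction.

**Step 9**
Reactants: 12 1-Ar-butane-1,3-dione; 13 2,2,6-trimethyl-4H-1,3-dioxin-4-one
Product: 15 3-(ArCO)-2,6-dimethyl-4H-pyran-4-one, via hemiketal 14 (not isolated)
Conditions: 13 (3 equiv), PhMe, 110 °C, 4 Å MS, acetone distilled off
Reagents that add atoms: 2,2,6-trimethyl-4H-1,3-dioxin-4-one (13), CC1=CC(=O)OC(C)(C)O1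
Why: At 110 °C dioxinone 13 loses acetone by cycloreversion to acetylketene, which reacts as a 1-oxadiene with the enol double bond on the acetyl side of diketone 12 (ketene carbon to the central carbon, acetyl oxygen to the enol carbon) in a formal [4+2] annulation, and the 2-hydroxy-2,3-dihydropyranone 14 then loses water to the 4-pyranone; the enol on the aroyl side is shielded by the two ortho substituents of ring B, and this acylketene annulation of enolised 1,3-dicarbonyl compounds is an established 4-pyranone synthesis.

**Step 10**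
Reactants: 15 3-(ArCO)-2,6-dimethyl-4H-pyran-4-one
Product: 17 (2,6-dihydroxy-4-methylphenyl)(Ar)methanone, via tetraketone 16 (not isolated)
Conditions: Mg(OMe)2 (8 equiv), MeOH containing 1–2 equiv H2O, 65 °C; cold dilute HCl to pH 5
Reagents that add atoms: none
Why: Hydroxide generated from Mg(OMe)2 and the added water adds to C6 of the pyranone (the end next to the ring CH), the ring opens to 3-aroylheptane-2,4,6-trione 16, held as the magnesium chelate of its triacylmethanide; the methyl carbon of the acetyl group inside the chelated unit, as its extended enolate, attacks the one unchelated ketone (the distal acetyl), and loss of water followed by enolisation gives the resorcinol. The closest known reaction type is the base-induced unfolding of 4-pyranones to poly-β-carbonyl chains that aromatise by aldol condensation to orcinols, as used in biomimetic polyketide cyclisations. The one ring closed, ring A, forms in the 6-(enolendo)-exo-trig mode. No stereocentre is created. The step needs site selectivity among three aldol pairings: the chelate lowers the electrophilicity of its three carbonyls and the aroyl carbonyl is flanked by the two ortho substituents of ring B, so only the distal acetyl should accept the nucleophile, which disfavours both the reverse aldol (leading to the 2,4-dihydroxy-6-methyl isomer) and closure onto the aroyl carbon (leading to a biaryl). Retro-Claisen loss of an acyl group is held back by using the chelating, weakly basic Mg(OMe)2 in methanol in place of hot aqueous hydroxide.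

**Step 11**
Reactants: 17 (2,6-dihydroxy-4-methylphenyl)(Ar)methanone
Product: 18 (2-hydroxy-6-methoxy-4-methylphenyl)(Ar)methanone
Conditions: MeI (1.1 equiv), K2CO3, acetone, rt
Reagents that add atoms: iodomethane, CI
Why: Williamson O-methylation; the two hydroxyls are equivalent, and after the first alkylation the remaining one is tied to the ketone by a hydrogen bond and is a far poorer nucleophile, so the reaction should stop at the monoether.

**Step 12**
Reactants: 18 (2-hydroxy-6-methoxy-4-methylphenyl)(Ar)methanone
Product: 19 (3-bromo-2-hydroxy-6-methoxy-4-methylphenyl)(Ar)methanone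
Conditions: NBS (1.0 equiv), i-Pr2NH (0.1 equiv), CH2Cl2, −20 to 0 °C, dark
Reagents that add atoms: N-bromosuccinimide, O=C1CCC(=O)N1Br
Why: Amine-mediated ortho-bromination of a phenol: NBS and i-Pr2NH form an N-bromoamine that is delivered through the hydrogen-bonded phenol to the adjacent carbon A-C4, which is also para to the methoxy group, while the ether-only ring B and the prenyl alkene, lacking a free phenol, should stay untouched at low temperature with one equivalent of NBS.

**Step 13**
Reactants: 19 (3-bromo-2-hydroxy-6-methoxy-4-methylphenyl)(Ar)methanone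
Product: 20 (3-bromo-2-hydroxy-6-methoxy-4-methylphenyl)[2-(hydroxymethyl)-3,5-bis(methoxymethoxy)-6-(3-methylbut-2-en-1-yl)phenyl]methanone
Conditions: Bu4NF, AcOH, THF, 0 °C to rt
Reagents that add atoms: none
Why: Fluoride cleaves the Si–O bond (desilylation); buffering with acetic acid keeps the medium near neutral, and acetal ethers, aryl bromide and ketone are inert.

**Step 14**
Reactants: 20 (3-bromo-2-hydroxy-6-methoxy-4-methylphenyl)[2-(hydroxymethyl)-3,5-bis(methoxymethoxy)-6-(3-methylbut-2-en-1-yl)phenyl]methanone
Product: 21 2-(3-bromo-2-hydroxy-6-methoxy-4-methylbenzoyl)-4,6-bis(methoxymethoxy)-3-(3-methylbut-2-en-1-yl)benzaldehyde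
Conditions: MnO2 (activated, excess), CH2Cl2, rt
Reagents that add atoms: none
Why: MnO2 oxidises benzylic alcohols selectively to aldehydes without over-oxidation, acting on the open hydroxy ketone tautomer; the chelated, bromine-bearing phenol is a poor substrate for this oxidant.

**Step 15**
Reactants: 21 2-(3-bromo-2-hydroxy-6-methoxy-4-methylbenzoyl)-4,6-bis(methoxymethoxy)-3-(3-methylbut-2-en-1-yl)benzaldehyde
Product: 22 Pestalone B, 2-(3-bromo-2-hydroxy-6-methoxy-4-methylbenzoyl)-4,6-dihydroxy-3-(3-methylbut-2-en-1-yl)benzaldehyde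
Conditions: 2 M aq HCl, MeOH/THF, rt
Reagents that add atoms: none
Why: Acid-catalysed acetal cleavage of the two aryl methoxymethyl ethers by methanol; dilute acid at room temperature is chosen so that the B-C5 hydroxyl does not add to the prenyl alkene (chroman formation), and no base is used after the aldehyde is unmasked because the ortho-formyl benzophenone is prone to base-induced hydride-shift lactonisation.

**Compound list**
1 | 3,5-dihydroxybenzoic acid | OC(=O)c1cc(O)cc(O)c1 | starting material
2 | methoxymethyl 3,5-bis(methoxymethoxy)benzoate | COCOC(=O)c1cc(OCOC)cc(OCOC)c1 | intermediate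
3 | 3,5-bis(methoxymethoxy)benzoic acid | OC(=O)c1cc(OCOC)cc(OCOC)c1 | intermediate
4 | N,N-diethyl-3,5-bis(methoxymethoxy)benzamide | CCN(CC)C(=O)c1cc(OCOC)cc(OCOC)c1 | intermediate
5 | 1-bromo-3-methylbut-2-ene | CC(C)=CCBr | starting material
6 | N,N-diethyl-3,5-bis(methoxymethoxy)-2-(3-methylbut-2-en-1-yl)benzamide | CCN(CC)C(=O)c1cc(OCOC)cc(OCOC)c1CC=C(C)C | intermediate
7 | N,N-diethyl-2-formyl-3,5-bis(methoxymethoxy)-6-(3-methylbut-2-en-1-yl)benzamide | CCN(CC)C(=O)c1c(C=O)c(OCOC)cc(OCOC)c1CC=C(C)C | intermediate
8 | N,N-diethyl-2-(hydroxymethyl)-3,5-bis(methoxymethoxy)-6-(3-methylbut-2-en-1-yl)benzamide | CCN(CC)C(=O)c1c(CO)c(OCOC)cc(OCOC)c1CC=C(C)C | intermediate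
9 | 4,6-bis(methoxymethoxy)-7-(3-methylbut-2-en-1-yl)-2-benzofuran-1(3H)-one | O=C1OCc2c1c(CC=C(C)C)c(OCOC)cc2OCOC | intermediate
10 | 1-[2-(hydroxymethyl)-3,5-bis(methoxymethoxy)-6-(3-methylbut-2-en-1-yl)phenyl]ethan-1-one | CC(=O)c1c(CO)c(OCOC)cc(OCOC)c1CC=C(C)C | intermediate
11 | 1-[3,5-bis(methoxymethoxy)-2-(3-methylbut-2-en-1-yl)-6-[(triisopropylsilyloxy)methyl]phenyl]ethan-1-one | CC(=O)c1c(CO[Si](C(C)C)(C(C)C)C(C)C)c(OCOC)cc(OCOC)c1CC=C(C)C | intermediate
12 | 1-[3,5-bis(methoxymethoxy)-2-(3-methylbut-2-en-1-yl)-6-[(triisopropylsilyloxy)methyl]phenyl]butane-1,3-dione | CC(=O)CC(=O)c1c(CO[Si](C(C)C)(C(C)C)C(C)C)c(OCOC)cc(OCOC)c1CC=C(C)C | intermediate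
13 | 2,2,6-trimethyl-4H-1,3-dioxin-4-one | CC1=CC(=O)OC(C)(C)O1 | starting material
14 | 3-[3,5-bis(methoxymethoxy)-2-(3-methylbut-2-en-1-yl)-6-[(triisopropylsilyloxy)methyl]benzoyl]-2-hydroxy-2,6-dimethyl-2,3-dihydro-4H-pyran-4-one (mixture of racemic diastereomers) | CC1=CC(=O)C(C(=O)c2c(CO[Si](C(C)C)(C(C)C)C(C)C)c(OCOC)cc(OCOC)c2CC=C(C)C)C(C)(O)O1 | intermediate
15 | 3-[3,5-bis(methoxymethoxy)-2-(3-methylbut-2-en-1-yl)-6-[(triisopropylsilyloxy)methyl]benzoyl]-2,6-dimethyl-4H-pyran-4-one | Cc1cc(=O)c(C(=O)c2c(CO[Si](C(C)C)(C(C)C)C(C)C)c(OCOC)cc(OCOC)c2CC=C(C)C)c(C)o1 | intermediate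
16 | 3-[3,5-bis(methoxymethoxy)-2-(3-methylbut-2-en-1-yl)-6-[(triisopropylsilyloxy)methyl]benzoyl]heptane-2,4,6-trione (keto form) | CC(=O)CC(=O)C(C(C)=O)C(=O)c1c(CO[Si](C(C)C)(C(C)C)C(C)C)c(OCOC)cc(OCOC)c1CC=C(C)C | intermediate
17 | (2,6-dihydroxy-4-methylphenyl)[3,5-bis(methoxymethoxy)-2-(3-methylbut-2-en-1-yl)-6-[(triisopropylsilyloxy)methyl]phenyl]methanone | Cc1cc(O)c(C(=O)c2c(CO[Si](C(C)C)(C(C)C)C(C)C)c(OCOC)cc(OCOC)c2CC=C(C)C)c(O)c1 | intermediate
18 | (2-hydroxy-6-methoxy-4-methylphenyl)[3,5-bis(methoxymethoxy)-2-(3-methylbut-2-en-1-yl)-6-[(triisopropylsilyloxy)methyl]phenyl]methanone | COc1cc(C)cc(O)c1C(=O)c1c(CO[Si](C(C)C)(C(C)C)C(C)C)c(OCOC)cc(OCOC)c1CC=C(C)C | intermediate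
19 | (3-bromo-2-hydroxy-6-methoxy-4-methylphenyl)[3,5-bis(methoxymethoxy)-2-(3-methylbut-2-en-1-yl)-6-[(triisopropylsilyloxy)methyl]phenyl]methanone | COc1cc(C)c(Br)c(O)c1C(=O)c1c(CO[Si](C(C)C)(C(C)C)C(C)C)c(OCOC)cc(OCOC)c1CC=C(C)C | intermediate
20 | (3-bromo-2-hydroxy-6-methoxy-4-methylphenyl)[2-(hydroxymethyl)-3,5-bis(methoxymethoxy)-6-(3-methylbut-2-en-1-yl)phenyl]methanone | COc1cc(C)c(Br)c(O)c1C(=O)c1c(CO)c(OCOC)cc(OCOC)c1CC=C(C)C | intermediate
21 | 2-(3-bromo-2-hydroxy-6-methoxy-4-methylbenzoyl)-4,6-bis(methoxymethoxy)-3-(3-methylbut-2-en-1-yl)benzaldehyde | COc1cc(C)c(Br)c(O)c1C(=O)c1c(C=O)c(OCOC)cc(OCOC)c1CC=C(C)C | intermediate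
22 | Pestalone B, 2-(3-bromo-2-hydroxy-6-methoxy-4-methylbenzoyl)-4,6-dihydroxy-3-(3-methylbut-2-en-1-yl)benzaldehyde | COc1cc(C)c(Br)c(O)c1C(=O)c1c(C=O)c(O)cc(O)c1CC=C(C)C | target

**Total step count:** 15 steps.
**Longest linear sequence:** 15 steps, from 1 to 22; compounds 5 and 13 enter as purchased partners.

**The three steps most likely to fail**

Step 10 (key step). The chelated triacylmethanide may lose an acyl group by retro-Claisen cleavage, or the aldol may pair the terminal methyl with a chelated carbonyl, so that ring A forms with the wrong substitution pattern or not at all. The fallback joins the two rings by carbonyl addition instead of growing ring A, and sets out from phthalide 9. Commercial 3-methoxy-5-methylphenol is treated with ethyl vinyl ether and catalytic PPTS to give 1-(1-ethoxyethoxy)-3-methoxy-5-methylbenzene F1. Lithiation between its two oxygens (n-BuLi, THF, 0 °C) and addition of the aryllithium to lactone 9 at −78 °C, with a cold quench, should give [2-(1-ethoxyethoxy)-6-methoxy-4-methylphenyl][2-(hydroxymethyl)-3,5-bis(methoxymethoxy)-6-(3-methylbut-2-en-1-yl)phenyl]methanone F2. TIPSCl and imidazole in DMF then give its triisopropylsilyl ether F3. PPTS in methanol at room temperature should cleave only the ethoxyethyl acetal, which is far more acid-labile than the methoxymethyl ethers, and the fallback comes back to the route at phenol 18.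

Step 9. Acetylketene may acylate the enol oxygen instead of the central carbon, may dimerise faster than it is trapped, or the annulation may engage the enol on the aroyl side so that the aryl group ends up on the pyranone ring. The fallback builds the pyranone by alkyne conjugate addition and sets out from diketone 12. Magnesium-mediated soft enolisation (MgCl2, pyridine, CH2Cl2, 0 °C) and C-acylation with but-2-ynoyl chloride should give 3-(ArCO)hept-5-yne-2,4-dione F4. Its acetyl enol oxygen adds to the ynone in a 6-endo-dig conjugate addition on treatment with Et3N or catalytic K2CO3, and the fallback comes back to the route at pyranone 15.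

Step 4. The base may remove a benzylic, allylic hydrogen of the prenyl CH2 (lateral metalation) or the ring hydrogen between the two acetal oxygens, instead of the hydrogen next to the amide. The fallback reverses the order of the two ortho substitutions so that no prenyl group is present during a metalation that follows it, and sets out from amide 4. Directed ortho-metalation (s-BuLi, TMEDA, THF, −78 °C) and a DMF quench give N,N-diethyl-2-formyl-3,5-bis(methoxymethoxy)benzamide F5. Trimethyl orthoformate, methanol and catalytic PPTS convert it into N,N-diethyl-2-(dimethoxymethyl)-3,5-bis(methoxymethoxy)benzamide F6, whose acetal hydrogen is far less acidic than an allylic benzylic CH2. A second metalation at the position between the amide and the OMOM group, transmetalation with CuBr·SMe2 and reaction with 5 give N,N-diethyl-2-(dimethoxymethyl)-3,5-bis(methoxymethoxy)-6-(3-methylbut-2-en-1-yl)benzamide F7. PPTS in wet acetone at room temperature hydrolyses the acetal, and the fallback comes back to the route at aldehyde 7.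

**Further compounds**
F1 | step 10 | 1-(1-ethoxyethoxy)-3-methoxy-5-methylbenzene (racemic) | CCOC(C)Oc1cc(C)cc(OC)c1
F2 | step 10 | [2-(1-ethoxyethoxy)-6-methoxy-4-methylphenyl][2-(hydroxymethyl)-3,5-bis(methoxymethoxy)-6-(3-methylbut-2-en-1-yl)phenyl]methanone (racemic) | CCOC(C)Oc1cc(C)cc(OC)c1C(=O)c1c(CO)c(OCOC)cc(OCOC)c1CC=C(C)C
F3 | step 10 | [2-(1-ethoxyethoxy)-6-methoxy-4-methylphenyl][3,5-bis(methoxymethoxy)-2-(3-methylbut-2-en-1-yl)-6-[(triisopropylsilyloxy)methyl]phenyl]methanone (racemic) | CCOC(C)Oc1cc(C)cc(OC)c1C(=O)c1c(CO[Si](C(C)C)(C(C)C)C(C)C)c(OCOC)cc(OCOC)c1CC=C(C)C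
F4 | step 9 | 3-[3,5-bis(methoxymethoxy)-2-(3-methylbut-2-en-1-yl)-6-[(triisopropylsilyloxy)methyl]benzoyl]hept-5-yne-2,4-dione | CC#CC(=O)C(C(C)=O)C(=O)c1c(CO[Si](C(C)C)(C(C)C)C(C)C)c(OCOC)cc(OCOC)c1CC=C(C)C
F5 | step 4 | N,N-diethyl-2-formyl-3,5-bis(methoxymethoxy)benzamide | CCN(CC)C(=O)c1cc(OCOC)cc(OCOC)c1C=O
F6 | step 4 | N,N-diethyl-2-(dimethoxymethyl)-3,5-bis(methoxymethoxy)benzamide | CCN(CC)C(=O)c1cc(OCOC)cc(OCOC)c1C(OC)OC
F7 | step 4 | N,N-diethyl-2-(dimethoxymethyl)-3,5-bis(methoxymethoxy)-6-(3-methylbut-2-en-1-yl)benzamide | CCN(CC)C(=O)c1c(CC=C(C)C)c(OCOC)cc(OCOC)c1C(OC)OC
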